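Read every 16.0 h, the three earlier runs came to a short meeting with one question about the grey run.

| flask | Sbt | Ptn | Ctl | Pdt | time |
|---|---|---|---|---|---|
| amber | 0.400 M | 1.20 M | 0.0400 M |  |  |
| ochre | 0.240 M | 1.04 M | 0.0400 M |  |  |
| violet | 0.400 M | 1.20 M | 0.0400 M | 0.120 M |  |
| grey | 0.400 M | 0.400 M | 0.120 M |  | 96 h |

- amber run (time / h: [Pdt] / M): 16: 0.0528; 32: 0.1293; 48: 0.1986; 64: 0.2490; 80: 0.2921; 96: 0.3262
- ochre run (time / h: [Pdt] / M): 16: 0.0351; 32: 0.0856; 48: 0.1302; 64: 0.1650; 80: 0.1888; 96: 0.2049
- violet run (time / h: [Pdt] / M): 16: 0.1724; 32: 0.2494; 48: 0.3159; 64: 0.3714; 80: 0.4137; 96: 0.4467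

(scatter of a reading: 0.001 M)

- Pdt in the grey run at 96 h, as a share of the Sbt charged

- Overall: Sbt + Ptn -> Pdt, with Ctl as catalyst.
- Constant volume, constant temperature.
- What is held in complexes is read along with the free species.
- "The second partner" is Ptn.

I proposed one measure, the turn time: cCtl charged divided by the rate, the hours one charged Ctl takes per Pdt made. I reported that amber, where Sbt is the limiting reagent, charged at less than Ptn, gave 9.24 h between 32 h and 48 h, around cSbt 0.236 M and cPtn 1.04 M. Between 80 h and 96 h it gave 18.8 h, around cSbt 0.0908 M and cPtn 0.891 M.

I argued that a turn is two waits in a row, one for Sbt and one for Ptn, each shrinking as the concentration of its own species grows. The Ptn part is my assumption, since these runs hardly move cPtn. Solving the two readings gave a Sbt constant of 79.2 M·min and a Ptn constant of 226 M·min, and each is divided by its own concentration to give its wait. Their sum is 306 M·min, the turn sum.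

I then turned to the grey run. Its charges are equal and are used one for one, so cSbt and cPtn stay equal, and the turn time is the turn sum over that concentration. So I worked with the fraction left, which loses the same share each hour, 0.0236 h⁻¹. Amber's first two readings, drawn back to zero, showed a lag of 4.96 h. That leaves 11.7 %, so I committed to 88.3 %.

The forecaster held to 66 %, with a range from 52 % to 80 %, on these grounds: “Assuming Ptn is first order (the data barely test this)”. My figure stands above that range.

The flask gives 84.9 %, which is 19 percentage points above the forecast.

    J + Sbt → Ctl.Sbt (0.8640 L mol⁻¹ h⁻¹)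
    Ctl.Sbt + Ptn → Pdt + J (0.3172 L mol⁻¹ h⁻¹)
    Ctl → J (0.1858 h⁻¹)
    J + X → G

In the grey run Ctl turned into J over the first hours, with a life of 5.38 h, and the reaction of J with X made no real difference to the answer. From then to 96 h J took up Sbt and Ctl.Sbt met Ptn, turn after turn, until what had not become Pdt, bound Sbt counted, came to 0.0604 M, less than the 0.120 M of Ctl charged. Read through the fraction left, that result gives a turn sum of 347 M·min against 306 M·min. In the ochre run the two waits give 19.3 h from a quarter to half of the Sbt charged, and the simulated times 23.6 h and 43.7 h lie 20.1 h apart.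

The earlier runs and the new flask are simulated on assumed constants; the scatter is artificial.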